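**Plan**

- Ring numbering used below: C1 (C=O), C2 (C–CH3), C3 (=CH), C4 (CHOH), C5 (CH–geranylgeranyl), C6 (CH2). Retrosynthesis: C1=O ⇐ 1,3-dithiane; C4–OH ⇐ C4=O; then cut C6–C1 and C3–C4, giving a C1–C2–C3 alkenyl piece and a C4–C5–C6 acryloyl piece.
- Enabling feature: C4 lies between the C2=C3 alkene and the C5–C6 edge. At the ketone level, C2–C6 form a cross-conjugated dienone C2=C3–C4(=O)–C5=C6, and its γ-carbon C1, acidified by two sulfur atoms, adds to C6 (the phorone → isophorone ring closure).
- Forward: geranylgeraniol → bromide → phosphonoacetamide alkylation → methylenation gives the 2-(geranylgeranyl)acrylamide (C4–C6). Methacrolein → bromoenal → dithiane gives C1–C3. One flask joins the two (acylation of the alkenyllithium, then base) and closes the only ring.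
- Stereochemistry: C5 is deliberately left epimerisable next to the C4 ketone. One asymmetric ketone hydrogenation with dynamic kinetic resolution sets C4 and C5 together (cis, 4S,5S). The E-alkenes come unchanged from geranylgeraniol.
- Last step: dithiane hydrolysis releases the C1 ketone in conjugation with C2=C3.

Key step: step 6

Assumption: trans-RuCl2(tolbinap)(dpen) is used as the enantiomer that delivers the (9S)-carbinol in step 7.

**Route**

Step 1
Reactants: 1 (2E,6E,10E)-geranylgeraniol
Product: 2 (2E,6E,10E)-geranylgeranyl bromide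
Conditions: PBr3 (0.4 equiv), Et2O, 0 °C
Reagents that add atoms: phosphorus tribromide, BrP(Br)Br
Why: PBr3 converts primary allylic alcohols of the farnesol type to the bromides by SN2 substitution at 0 °C without allylic transposition, so the three E-trisubstituted alkenes should be retained.

Step 2
Reactants: 2 (2E,6E,10E)-geranylgeranyl bromide; 3 diethyl {2-[methoxy(methyl)amino]-2-oxoethyl}phosphonate
Product: 4 diethyl {(4E,8E,12E)-1-[methoxy(methyl)amino]-5,9,13,17-tetramethyl-1-oxooctadeca-4,8,12,16-tetraen-2-yl}phosphonate (racemic)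
Conditions: NaH, THF, 0 °C; 3 (1.5 equiv); then 2, 0 → 25 °C
Reagents that add atoms: none
Why: The sodium salt of the stabilised phosphonoacetamide carbanion should be C-alkylated by the primary allylic bromide in an SN2 reaction (phosphonoacetate alkylation), with excess 3 suppressing dialkylation.

Step 3
Reactants: 4 diethyl {(4E,8E,12E)-1-[methoxy(methyl)amino]-5,9,13,17-tetramethyl-1-oxooctadeca-4,8,12,16-tetraen-2-yl}phosphonate
Product: 5 (4E,8E,12E)-N-methoxy-N,5,9,13,17-pentamethyl-2-methylideneoctadeca-4,8,12,16-tetraenamide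
Conditions: NaH, THF, 0 °C; (CH2O)n, 50 °C
Reagents that add atoms: formaldehyde (from paraformaldehyde), C=O
Why: Horner–Wadsworth–Emmons methylenation of the α-substituted phosphonate with formaldehyde should give the 1,1-disubstituted acrylamide, in which no alkene geometry arises.

Step 4
Reactants: 6 methacrolein
Product: 8 (2E)-3-bromo-2-methylprop-2-enal, via 2,3-dibromo-2-methylpropanal 7 (not isolated)
Conditions: Br2, CH2Cl2, −20 °C; then Et3N, 0 → 25 °C
Reagents that add atoms: bromine, BrBr
Why: Bromine addition to the enal C=C followed by amine-induced loss of HBr (bromination–dehydrobromination) should give the β-bromo enal as the stable E isomer, and the geometry is erased in step 6 in any case.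

Step 5
Reactants: 8 (2E)-3-bromo-2-methylprop-2-enal
Product: 9 2-[(1E)-1-bromoprop-1-en-2-yl]-1,3-dithiane
Conditions: HS(CH2)3SH, BF3·OEt2, CH2Cl2, −20 → 0 °C
Reagents that add atoms: propane-1,3-dithiol, SCCCS
Why: Lewis-acid-catalysed dithioacetalisation of the aldehyde (1,3-dithiane formation) should outrun thiol conjugate addition at low temperature and installs the two sulfur atoms that later acidify C1–H.

Step 6
Reactants: 9 2-[(1E)-1-bromoprop-1-en-2-yl]-1,3-dithiane; 5 (4E,8E,12E)-N-methoxy-N,5,9,13,17-pentamethyl-2-methylideneoctadeca-4,8,12,16-tetraenamide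
Product: 13 rac-7-methyl-10-[(2E,6E,10E)-3,7,11,15-tetramethylhexadeca-2,6,10,14-tetraen-1-yl]-1,5-dithiaspiro[5.5]undec-7-en-9-one, via alkenyllithium 10 (not isolated), via lithium hemiaminal adduct 11 (not isolated), via cross-conjugated dienone 12 (not isolated)
Conditions: t-BuLi (2 equiv), Et2O, −78 °C; then 5, THF, −78 °C; then MeOH, DBU, −78 → 25 °C, 0.02 M
Reagents that add atoms: none
Why: Bromine–lithium exchange gives alkenyllithium 10 with retention, which adds to the carbonyl of N-methoxy-N-methylamide 5 to give the chelated adduct 11 (stable, so no second addition); methanol releases dienone 12, and DBU removes the doubly sulfur-stabilised γ-proton at C1 to give a dienolate (a 3-oxidohexatriene) in which rotation about C2–C3 is free, so the E geometry of 9 is of no consequence. The dienolate closes C1 onto C6 by a 6-endo-trig intramolecular Michael addition (equally a disrotatory 6π ring closure), the mode by which phorone gives isophorone, and α-protonation leaves the conjugated enone 13. The closest known reaction types are ketone synthesis from an alkenyllithium and an N-methoxy-N-methylamide, and base-mediated cycloisomerisation of cross-conjugated dienones. The only new stereocentre, C5, arises by enolate protonation and is not controlled, which is intended, because it stays epimerisable α to the C4 ketone and is set in step 7. The selectivities needed are carbonyl over conjugate addition (hard organolithium, chelating amide, −78 °C), deprotonation at C1–H and not at the C2 methyl (the two sulfur atoms make C1–H far more acidic), and six- over four-membered closure (attack through C1, not C3); high dilution suppresses intermolecular Michael addition.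

Step 7
Reactants: 13 rac-7-methyl-10-[(2E,6E,10E)-3,7,11,15-tetramethylhexadeca-2,6,10,14-tetraen-1-yl]-1,5-dithiaspiro[5.5]undec-7-en-9-one
Product: 14 (9S,10S)-7-methyl-10-[(2E,6E,10E)-3,7,11,15-tetramethylhexadeca-2,6,10,14-tetraen-1-yl]-1,5-dithiaspiro[5.5]undec-7-en-9-ol
Conditions: trans-RuCl2(tolbinap)(dpen) (1 mol%; diphosphine and diamine of opposite descriptors, using the enantiomer of the complex that gives 14), KOt-Bu (10 mol%), H2 (10 atm), i-PrOH, 25 °C
Reagents that add atoms: none
Why: Noyori asymmetric hydrogenation reduces the C=O of enones and leaves C=C bonds alone, and under its basic conditions C5 epimerises through the enolate, so dynamic kinetic resolution should funnel the racemate to one cis alcohol: the catalyst fixes C4 by face-selective hydride delivery and reacts faster with the ketone enantiomer whose C5 substituent lies trans to the incoming hydride, which puts OH and the side chain cis.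

Step 8
Reactants: 14 (9S,10S)-7-methyl-10-[(2E,6E,10E)-3,7,11,15-tetramethylhexadeca-2,6,10,14-tetraen-1-yl]-1,5-dithiaspiro[5.5]undec-7-en-9-ol
Product: 15 (4S,5S)-4-hydroxy-2-methyl-5-[(2E,6E,10E)-3,7,11,15-tetramethylhexadeca-2,6,10,14-tetraen-1-yl]cyclohex-2-en-1-one
Conditions: MeI, CaCO3, MeCN/H2O (4:1), 40 °C
Reagents that add atoms: water, O
Why: S-Methylation of the 1,3-dithiane and buffered hydrolysis of the resulting sulfonium ion (alkylative dethioacetalisation) should unmask the C1 ketone in conjugation with C2=C3 under near-neutral conditions that spare the trisubstituted alkenes and the γ-hydroxy enone and touch no stereocentre.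

**Compound list**

1 | (2E,6E,10E)-geranylgeraniol | CC(C)=CCC/C(C)=C/CC/C(C)=C/CC/C(C)=C/CO | starting material
2 | (2E,6E,10E)-geranylgeranyl bromide | CC(C)=CCC/C(C)=C/CC/C(C)=C/CC/C(C)=C/CBr | intermediate
3 | diethyl {2-[methoxy(methyl)amino]-2-oxoethyl}phosphonate | CCOP(=O)(OCC)CC(=O)N(C)OC | starting material
4 | diethyl {(4E,8E,12E)-1-[methoxy(methyl)amino]-5,9,13,17-tetramethyl-1-oxooctadeca-4,8,12,16-tetraen-2-yl}phosphonate (racemic) | CC(C)=CCC/C(C)=C/CC/C(C)=C/CC/C(C)=C/CC(C(=O)N(C)OC)P(=O)(OCC)OCC | intermediate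
5 | (4E,8E,12E)-N-methoxy-N,5,9,13,17-pentamethyl-2-methylideneoctadeca-4,8,12,16-tetraenamide | CC(C)=CCC/C(C)=C/CC/C(C)=C/CC/C(C)=C/CC(=C)C(=O)N(C)OC | intermediate
6 | methacrolein | CC(=C)C=O | starting material
7 | 2,3-dibromo-2-methylpropanal (racemic, not isolated) | O=CC(C)(Br)CBr | intermediate
8 | (2E)-3-bromo-2-methylprop-2-enal | Br/C=C(C)/C=O | intermediate
9 | 2-[(1E)-1-bromoprop-1-en-2-yl]-1,3-dithiane | Br/C=C(C)/C1SCCCS1 | intermediate
10 | [(1E)-2-(1,3-dithian-2-yl)prop-1-en-1-yl]lithium (not isolated) | [Li]/C=C(C)/C1SCCCS1 | intermediate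
11 | lithium (4E)-5-(1,3-dithian-2-yl)-3-[methoxy(methyl)amino]-2-[(2E,6E,10E)-3,7,11,15-tetramethylhexadeca-2,6,10,14-tetraen-1-yl]hexa-1,4-dien-3-olate (racemic, not isolated) | CC(C)=CCC/C(C)=C/CC/C(C)=C/CC/C(C)=C/CC(=C)C(O[Li])(N(C)OC)/C=C(C)/C1SCCCS1 | intermediate
12 | (4E)-5-(1,3-dithian-2-yl)-2-[(2E,6E,10E)-3,7,11,15-tetramethylhexadeca-2,6,10,14-tetraen-1-yl]hexa-1,4-dien-3-one (not isolated) | CC(C)=CCC/C(C)=C/CC/C(C)=C/CC/C(C)=C/CC(=C)C(=O)/C=C(C)/C1SCCCS1 | intermediate
13 | rac-7-methyl-10-[(2E,6E,10E)-3,7,11,15-tetramethylhexadeca-2,6,10,14-tetraen-1-yl]-1,5-dithiaspiro[5.5]undec-7-en-9-one | CC(C)=CCC/C(C)=C/CC/C(C)=C/CC/C(C)=C/CC1CC2(SCCCS2)C(C)=CC1=O | intermediate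
14 | (9S,10S)-7-methyl-10-[(2E,6E,10E)-3,7,11,15-tetramethylhexadeca-2,6,10,14-tetraen-1-yl]-1,5-dithiaspiro[5.5]undec-7-en-9-ol | CC(C)=CCC/C(C)=C/CC/C(C)=C/CC/C(C)=C/C[C@H]1CC2(SCCCS2)C(C)=C[C@H]1O | intermediate
15 | (4S,5S)-4-hydroxy-2-methyl-5-[(2E,6E,10E)-3,7,11,15-tetramethylhexadeca-2,6,10,14-tetraen-1-yl]cyclohex-2-en-1-one | CC(C)=CCC/C(C)=C/CC/C(C)=C/CC/C(C)=C/C[C@H]1CC(=O)C(C)=C[C@H]1O | target

**Step count and risks**

Total step count: 8. Longest linear sequence: 6 steps (1, 2, 3, 6, 7, 8).

Steps most likely to fail: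

1. Step 7. The thioacetal sulfur may bind and inhibit the ruthenium catalyst, or reduction may outrun epimerisation at C5, so that dynamic resolution is lost and a mixture of diastereomers and enantiomers results. Fallback, from 13 back to 14: reduction with LiBH(s-Bu)3 (THF, −78 °C), whose equatorial hydride delivery should give the racemic cis alcohol rac-(9S*,10S*)-7-methyl-10-[(2E,6E,10E)-3,7,11,15-tetramethylhexadeca-2,6,10,14-tetraen-1-yl]-1,5-dithiaspiro[5.5]undec-7-en-9-ol F1. Lipase-catalysed kinetic resolution (Burkholderia cepacia lipase, vinyl acetate, t-BuOMe) should then acylate the (9S,10S) enantiomer, as the empirical rule for secondary alcohols predicts, to give (9S,10S)-7-methyl-10-[(2E,6E,10E)-3,7,11,15-tetramethylhexadeca-2,6,10,14-tetraen-1-yl]-1,5-dithiaspiro[5.5]undec-7-en-9-yl acetate F2, which is separated from the unreacted antipode and methanolysed (K2CO3, MeOH) to 14.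

2. Step 6. Proton transfer from a dithiane C–H to the alkenyllithium before acylation, conjugate instead of carbonyl addition to the acrylamide, or capture of the dienone by the liberated amine or by oligomerisation before ring closure would each lower the yield of the one-flask annulation. Fallback, from 5 (with 9) back to 13: reduction of 5 with i-Bu2AlH (THF, −78 °C) to (4E,8E,12E)-5,9,13,17-tetramethyl-2-methylideneoctadeca-4,8,12,16-tetraenal F3; addition of alkenyllithium 10 (made from 9 as in step 6) to give the racemic bis-allylic alcohol (4E)-5-(1,3-dithian-2-yl)-2-[(2E,6E,10E)-3,7,11,15-tetramethylhexadeca-2,6,10,14-tetraen-1-yl]hexa-1,4-dien-3-ol F4; oxidation with MnO2 (CH2Cl2) to dienone 12 in the absence of any amine; and a separate cyclisation of isolated 12 with DBU (THF, high dilution) to 13.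

3. Step 8. S-Alkylation at the hindered spiro centre may be slow, and hydrogen iodide that escapes the buffer could dehydrate the γ-hydroxy enone towards a phenol as it forms. Fallback, from 14 back to 15: silylation (TBSCl, imidazole, DMF) to tert-butyl({(9S,10S)-7-methyl-10-[(2E,6E,10E)-3,7,11,15-tetramethylhexadeca-2,6,10,14-tetraen-1-yl]-1,5-dithiaspiro[5.5]undec-7-en-9-yl}oxy)dimethylsilane F5; oxidative dithiane cleavage with Dess–Martin periodinane (MeCN/CH2Cl2/H2O) to (4S,5S)-4-{[tert-butyl(dimethyl)silyl]oxy}-2-methyl-5-[(2E,6E,10E)-3,7,11,15-tetramethylhexadeca-2,6,10,14-tetraen-1-yl]cyclohex-2-en-1-one F6; and desilylation with HF·pyridine (THF, 0 °C) to 15.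

Further compounds
F1 | step 7 | rac-(9S*,10S*)-7-methyl-10-[(2E,6E,10E)-3,7,11,15-tetramethylhexadeca-2,6,10,14-tetraen-1-yl]-1,5-dithiaspiro[5.5]undec-7-en-9-ol (racemate, one enantiomer drawn) | CC(C)=CCC/C(C)=C/CC/C(C)=C/CC/C(C)=C/C[C@H]1CC2(SCCCS2)C(C)=C[C@H]1O
F2 | step 7 | (9S,10S)-7-methyl-10-[(2E,6E,10E)-3,7,11,15-tetramethylhexadeca-2,6,10,14-tetraen-1-yl]-1,5-dithiaspiro[5.5]undec-7-en-9-yl acetate | CC(C)=CCC/C(C)=C/CC/C(C)=C/CC/C(C)=C/C[C@H]1CC2(SCCCS2)C(C)=C[C@H]1OC(C)=O
F3 | step 6 | (4E,8E,12E)-5,9,13,17-tetramethyl-2-methylideneoctadeca-4,8,12,16-tetraenal | CC(C)=CCC/C(C)=C/CC/C(C)=C/CC/C(C)=C/CC(=C)C=O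
F4 | step 6 | (4E)-5-(1,3-dithian-2-yl)-2-[(2E,6E,10E)-3,7,11,15-tetramethylhexadeca-2,6,10,14-tetraen-1-yl]hexa-1,4-dien-3-ol (racemic) | CC(C)=CCC/C(C)=C/CC/C(C)=C/CC/C(C)=C/CC(=C)C(O)/C=C(C)/C1SCCCS1
F5 | step 8 | tert-butyl({(9S,10S)-7-methyl-10-[(2E,6E,10E)-3,7,11,15-tetramethylhexadeca-2,6,10,14-tetraen-1-yl]-1,5-dithiaspiro[5.5]undec-7-en-9-yl}oxy)dimethylsilane | CC(C)=CCC/C(C)=C/CC/C(C)=C/CC/C(C)=C/C[C@H]1CC2(SCCCS2)C(C)=C[C@H]1O[Si](C)(C)C(C)(C)C
F6 | step 8 | (4S,5S)-4-{[tert-butyl(dimethyl)silyl]oxy}-2-methyl-5-[(2E,6E,10E)-3,7,11,15-tetramethylhexadeca-2,6,10,14-tetraen-1-yl]cyclohex-2-en-1-one | CC(C)=CCC/C(C)=C/CC/C(C)=C/CC/C(C)=C/C[C@H]1CC(=O)C(C)=C[C@H]1O[Si](C)(C)C(C)(C)C
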